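(The earlier runs and the new flask stem from a simulated flask with constants of no real substance.)

In the violet run, charged with 29 mM of starting material, ring stood at 69.4% at the last reading. In the ochre run, charged with 64 mM, it stood at 52.9%.

| run | time / min | ring / % | crystals / % |
|---|---|---|---|
| violet | 6.00 | 29.4 | 17.0 |
| violet | 10.0 | 40.5 | 28.8 |
| violet | 20.0 | 55.5 | 45.1 |
| violet | 40.0 | 65.3 | 57.0 |
| violet | 80.0 | 69.4 | 59.9 |
| ochre | 6.00 | 25.8 | 18.9 |
| ochre | 20.0 | 45.0 | 37.8 |
| ochre | 30.0 | 48.6 | 44.9 |
| ochre | 50.0 | 52.7 | 47.1 |
| ochre | 80.0 | 52.9 | 49.2 |

(each reading ± 0.5 percentage points)

Our flask gets 43 mM, 1.48 times the violet charge, and stands for 1.0 h.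

1. ring and crystals together at 1.0 h, in percent of the starting material charged
2. concentration of ring in solution at 1.0 h, in percent of saturation

- for ring the crystals are counted in
- as a solid, counted per litre of solution: crystals

We take two competing times: a closure time that ignores the charge, and a coupling time that shortens as [starting material] grows. Closure time over coupling time at the start is the competition number N, a selectivity factor. Integrated, the final ring share is the natural log of one plus N, divided by N.

For N of one this gives 69.3%, which lies within 0.5 percentage points of the last violet reading, so we take N as a flask's charge over the violet charge. The ochre run then gives 52.8% against its last reading of 52.9%, and our flask 61.3%.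

The first violet reading puts the closure time at about 20.4 min or less, so our flask runs about 2.94 such times or more, and we commit to just under its final share. Ring minus crystals at the last readings is 2.76 mM in the violet run and 2.37 mM in the ochre run. Our flask makes about 26.4 mM of ring, so we expect crystals and a saturated solution.

The forecast says 61.4% and 101%: “the solution should be essentially saturated”.

The flask gives 60.8% and 100%.

    starting material → ring (k = 0.0679 min⁻¹)
    2 starting material → open dimer (k = 1.16 M⁻¹ min⁻¹)
    crystals ⇌ ring, rate k3*(cs3 - [ring]) while solid is left; crystals form when [ring] > cs3 (solubility = 2.70 mM, k = 1.59 min⁻¹)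

At the start of our flask, the step to ring uses starting material at 0.68 of the rate of the step to open dimer, and our one over N, read from the runs, is 0.676. The neighbour charged with 110 mM has N of 3.79, so the same reckoning gives 41.3%. That neighbour reaches 41.1%, with open dimer at 58.5% of its charge.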